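**Plan**

- Labels: ring A = dimethoxybenzene of the indane; ring B = cyclopentane holding Ca (ArCH on ring A), Cb and Cc (fusion carbons); ring C = cyclopentane Cb–Cd–D1–D2–Cc (Cd = ArCH on ring D); ring D = central arene (D1 bears Cd, D2 bears Cc, D3 H, D4 OMe, D5 bears C3, D6 bears O1); ring E = dihydrofuran O1–C2–C3.
- Cuts, last-formed bond first: eight O–CH3 bonds; Cd–aryl (carbinol cation plus anisole); Cb–CO2Me; then D6–O1 and D1–Cd in one operation. This is possible because ring D carries O1 and Cd on the adjacent carbons D6 and D1, each the terminus of a five-membered ring (E and C), which are the two ends of an aryne bond.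
- The aryne precursor is cut at C3–D5 (ketone α-arylation), Ca–ring A (Friedel–Crafts closure of ring B) and Cb–Cc (allylic alkylation of an arylmalonate). The electrophile for D1 is one ester of a gem-diester on Cb, so Cb has no acidic hydrogen and one ester is always cis to ring D.
- Forward order: ring D aldehyde → cinnamyl carbonate → Cb–Cc bond → ring B → side chain on D5 → ortho-silyl triflate (silicon on D6, triflate on D1, the phenol oxygen of the starting aldehyde) → rings E and C together → aryl on Cd → demethylation.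
- Stereochemistry: Cc from iridium-catalysed allylic alkylation; Ca trans to ring D from the cationic cyclisation; C2 and C3 from ruthenium transfer hydrogenation with dynamic kinetic resolution; Cb from the forced cis fusion; Cd from convex-face arylation.

Key step: step 19

Assumption: the absolute sense of the iridium allylation and of the ruthenium transfer hydrogenation is taken from the accepted models for aryl allyl carbonates and aryl ketones; if either proves opposite, the antipodal ligand is used.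

**Route**

Step 1
Reactants: 1 4-bromo-2,5-dimethoxybenzaldehyde
Product: 2 4-bromo-2-hydroxy-5-methoxybenzaldehyde
Conditions: BCl3 (1.1 equiv), CH2Cl2, −78 → 0 °C; aq. work-up
Reagents that add atoms: none
Why: Chelation-controlled Lewis-acid demethylation cleaves only the methyl ether that can bind boron together with the ortho formyl oxygen.

Step 2
Reactants: 2 4-bromo-2-hydroxy-5-methoxybenzaldehyde
Product: 3 2-(benzyloxy)-4-bromo-5-methoxybenzaldehyde
Conditions: BnBr, K2CO3, DMF, 25 °C
Reagents that add atoms: benzyl bromide, BrCc1ccccc1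
Why: Williamson etherification of the phenoxide gives a benzyl ether that should withstand the later carbanion, Grignard and Lewis-acid steps.

Step 3
Reactants: 3 2-(benzyloxy)-4-bromo-5-methoxybenzaldehyde
Product: 4 methyl (E)-3-[2-(benzyloxy)-4-bromo-5-methoxyphenyl]prop-2-enoate
Conditions: (MeO)2P(O)CH2CO2Me, NaH, THF, 0 → 25 °C
Reagents that add atoms: trimethyl phosphonoacetate, COC(=O)CP(=O)(OC)OC
Why: Horner–Wadsworth–Emmons olefination of an aryl aldehyde with a stabilised phosphonate anion should give the (E)-cinnamate.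

Step 4
Reactants: 4 methyl (E)-3-[2-(benzyloxy)-4-bromo-5-methoxyphenyl]prop-2-enoate
Product: 5 (E)-3-[2-(benzyloxy)-4-bromo-5-methoxyphenyl]prop-2-en-1-ol
Conditions: DIBAL-H (2.2 equiv), CH2Cl2, −78 °C; Rochelle salt
Reagents that add atoms: none
Why: 1,2-Reduction of the conjugated ester by the aluminium hydride gives the allylic alcohol and leaves the aryl bromide untouched.

Step 5
Reactants: 5 (E)-3-[2-(benzyloxy)-4-bromo-5-methoxyphenyl]prop-2-en-1-ol
Product: 6 (E)-3-[2-(benzyloxy)-4-bromo-5-methoxyphenyl]prop-2-en-1-yl methyl carbonate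
Conditions: ClCO2Me, pyridine, CH2Cl2, 0 °C
Reagents that add atoms: methyl chloroformate, COC(=O)Cl
Why: O-Acylation of the primary allylic alcohol installs the carbonate leaving group needed for allylic substitution.

Step 6
Reactants: 7 methyl 2-(3,5-dimethoxyphenyl)acetate
Product: 8 dimethyl 2-(3,5-dimethoxyphenyl)propanedioate
Conditions: NaH (2.2 equiv), (MeO)2CO, THF, 65 °C; then 1 M HCl
Reagents that add atoms: dimethyl carbonate, COC(=O)OC
Why: Claisen-type C-acylation of the arylacetate enolate is driven to completion by deprotonation of the more acidic arylmalonate.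

Step 7
Reactants: 6 (E)-3-[2-(benzyloxy)-4-bromo-5-methoxyphenyl]prop-2-en-1-yl methyl carbonate; 8 dimethyl 2-(3,5-dimethoxyphenyl)propanedioate
Product: 10 dimethyl 2-{(1R)-1-[2-(benzyloxy)-4-bromo-5-methoxyphenyl]prop-2-en-1-yl}-2-(3,5-dimethoxyphenyl)propanedioate, via sodium arylmalonate 9 (not isolated)
Conditions: 8, NaH, THF, 0 °C; then 6, [Ir(cod)Cl]2 (2 mol%), (Ra,Rc,Rc)-O,O′-(1,1′-binaphthalene-2,2′-diyl) N,N-bis(1-phenylethyl)phosphoramidite (4 mol%, pre-activated with n-PrNH2), THF, 35 °C
Reagents that add atoms: none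
Why: Iridium-catalysed asymmetric allylic alkylation with a cyclometalated phosphoramidite catalyst places stabilised carbon nucleophiles at the aryl-bearing allyl terminus, and the ligand-controlled face of attack sets Cc as R.

Step 8
Reactants: 10 dimethyl 2-{(1R)-1-[2-(benzyloxy)-4-bromo-5-methoxyphenyl]prop-2-en-1-yl}-2-(3,5-dimethoxyphenyl)propanedioate
Product: 11 dimethyl 2-{(1R)-1-[2-(benzyloxy)-4-bromo-5-methoxyphenyl]-2-oxoethyl}-2-(3,5-dimethoxyphenyl)propanedioate
Conditions: OsO4 (2 mol%), NaIO4 (4 equiv), 2,6-lutidine, dioxane/H2O 3:1, 25 °C; used at once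
Reagents that add atoms: osmium tetroxide, O=[Os](=O)(=O)=O; sodium periodate, [Na+].[O-]I(=O)(=O)=O
Why: Lemieux–Johnson cleavage of the terminal alkene under lutidine buffering should spare the electron-rich arenes and the α-aryl stereocentre Cc.

Step 9
Reactants: 11 dimethyl 2-{(1R)-1-[2-(benzyloxy)-4-bromo-5-methoxyphenyl]-2-oxoethyl}-2-(3,5-dimethoxyphenyl)propanedioate
Product: 12 dimethyl 2-{(1R)-1-[2-(benzyloxy)-4-bromo-5-methoxyphenyl]-2-hydroxy-2-(4-methoxyphenyl)ethyl}-2-(3,5-dimethoxyphenyl)propanedioate (both carbinol epimers)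
Conditions: 4-MeOC6H4MgBr (1.3 equiv), THF, −78 °C; aq. NH4Cl at −78 °C
Reagents that add atoms: 4-methoxyphenylmagnesium bromide, COc1ccc([Mg]Br)cc1
Why: Grignard 1,2-addition to the aldehyde is far faster at −78 °C than attack on the hindered neopentyl-type esters, and the new carbinol centre is erased in the next step so both epimers serve.

Step 10
Reactants: 12 carbinol (both epimers)
Product: 13 dimethyl (2R,3R)-2-[2-(benzyloxy)-4-bromo-5-methoxyphenyl]-4,6-dimethoxy-3-(4-methoxyphenyl)-2,3-dihydro-1H-indene-1,1-dicarboxylate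
Conditions: Bi(OTf)3 (5 mol%), CH2Cl2, −20 → 0 °C
Reagents that add atoms: none
Why: Ionisation of the 4-methoxybenzylic alcohol gives a stabilised cation that is captured by the ortho carbon of ring A, which is ortho and para to its two methoxy groups (intramolecular Friedel–Crafts alkylation closing ring B), and the aryl group on Ca should settle trans to ring D on Cc in the five-membered transition state.

Step 11
Reactants: 14 3,5-dimethoxybenzyl bromide; 15 4-methoxybenzoyl chloride
Product: 17 2-(3,5-dimethoxyphenyl)-1-(4-methoxyphenyl)ethan-1-one, via (3,5-dimethoxybenzyl)zinc bromide 16 (not isolated)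
Conditions: Zn dust, LiCl, THF, 25 °C; then 15, Pd(PPh3)4 (2 mol%), THF, 25 °C
Reagents that add atoms: none
Why: Zinc insertion into the benzylic bromide followed by Negishi acylation with the acid chloride gives the deoxybenzoin without Wurtz coupling.

Step 12
Reactants: 13 indane diester bromide; 17 2-(3,5-dimethoxyphenyl)-1-(4-methoxyphenyl)ethan-1-one
Product: 18 benzyl-protected triaryl ketone (13 with CH(3,5-dimethoxyphenyl)C(=O)(4-methoxyphenyl) on D5 in place of Br; both C3 epimers)
Conditions: Pd2(dba)3 (2.5 mol%), XPhos (6 mol%), K3PO4 (2.5 equiv), toluene, 100 °C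
Reagents that add atoms: none
Why: Palladium-catalysed α-arylation of the ketone enolate couples at an aryl bromide that has only one ortho substituent, and the more acidic product rests as its enolate so it is not arylated again.

Step 13
Reactants: 18 benzyl-protected triaryl ketone
Product: 19 phenol ketone (18 with OH on D1; both C3 epimers)
Conditions: H2 (1 atm), Pd/C (10 wt%), EtOAc, 25 °C
Reagents that add atoms: none
Why: Hydrogenolysis of the benzyl ether frees the phenol at a stage where no aryl halide or benzylic alcohol is present and the hindered aryl ketone reacts much more slowly.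

Step 14
Reactants: 19 phenol ketone
Product: 20 (1S,2S)-alcohol (side chain D5–C3H(3,5-dimethoxyphenyl)–C2H(OH)(4-methoxyphenyl); C3 S; C2 S)
Conditions: RuCl[(S,S)-TsDPEN](p-cymene) (2 mol%), HCO2H/Et3N 5:2, DMF, 40 °C
Reagents that add atoms: none
Why: Noyori–Ikariya transfer hydrogenation with dynamic kinetic resolution, in which the doubly benzylic α-centre racemises through the enol in the amine buffer, the catalyst sets C2 as S, and the matched Felkin–Anh pairing (hydride anti to the bulky ring D substituent) selects the ketone epimer with C3 S.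

Step 15
Reactants: 20 (1S,2S)-alcohol
Product: 21 bromophenol (20 with Br on D6)
Conditions: NBS (1.0 equiv), i-Pr2NH (10 mol%), CH2Cl2, −78 °C
Reagents that add atoms: N-bromosuccinimide, O=C1CCC(=O)N1Br
Why: Amine-mediated ortho-bromination of the phenol goes to D6, the only free position ortho to the hydroxyl (para is blocked by OMe), and at −78 °C should outpace bromination of the methyl-ether rings.

Step 16
Reactants: 21 bromophenol
Product: 23 ortho-silyl phenol (SiMe3 on D6; OH on D1; OH on C2), via bis(trimethylsilyl) ether 22 (not isolated)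
Conditions: HMDS, THF, 65 °C, concentrate; n-BuLi (1.1 equiv), THF, −100 °C; H2O; then K2CO3 (cat.), MeOH, 0 °C
Reagents that add atoms: hexamethyldisilazane, C[Si](C)(C)N[Si](C)(C)C
Why: Bromine–lithium exchange at −100 °C followed by anionic retro-Brook migration of silicon from oxygen to the ortho carbon is the standard entry to ortho-silyl phenols, the aryllithium on D6 cannot reach the esters on Cb, and methanolysis gives the same diol whichever silyl ether donates silicon.

Step 17
Reactants: 23 ortho-silyl phenol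
Product: 24 aryl triflate (OTf on D1; SiMe3 on D6; free OH on C2)
Conditions: PhNTf2 (1.2 equiv), Et3N, DMAP (cat.), CH2Cl2, 25–40 °C
Reagents that add atoms: N-phenylbis(trifluoromethanesulfonimide), O=S(=O)(N(c1ccccc1)S(=O)(=O)C(F)(F)F)C(F)(F)F
Why: The mild triflimide reagent sulfonylates the phenoxide selectively and leaves the neutral secondary alcohol alone.

Step 18
Reactants: 24 aryl triflate
Product: 25 aryne precursor (OTf on D1; SiMe3 on D6; OSiMe3 on C2; gem-diester on Cb)
Conditions: 1-(trimethylsilyl)imidazole, CH2Cl2, 25 °C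
Reagents that add atoms: 1-(trimethylsilyl)imidazole, C[Si](C)(C)n1ccnc1
Why: Silyl transfer from the N-silylimidazole to the secondary alcohol is neutral and fluoride-free, so the silyl triflate survives.

Step 19
Reactants: 25 aryne precursor
Product: 28 pentacyclic keto ester (rings C and E closed; Cd = C=O; CO2Me on Cb), via aryne alkoxide 26 (not isolated), via aryl potassium 27 (not isolated)
Conditions: KF (spray-dried, 4 equiv), 18-crown-6 (4 equiv), THF (0.005 M), 0 → 25 °C
Reagents that add atoms: none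
Why: Proposed new method: fluoride removes the O-silyl group to give the potassium alkoxide and attacks the aryl silicon on D6 so that triflate leaves from D1 and the D1–D6 aryne forms; the alkoxide adds to D6 and the aryl anion thus placed on D1 acylates itself on the neighbouring ester with loss of methoxide, the closest known reaction types being intramolecular alkoxide and amide additions to arynes and aryne annulations of salicylates in which the aryl anion is trapped by an ester. Ring E closes by 5-exo attack of oxygen on the in-plane aryne orbital and ring C by 5-exo-trig attack of the aryl anion on the ester carbonyl. C2 and C3 are not touched (the C2–O bond is kept), so the trans dihydrofuran follows from the (1S,2S) side chain, and the new quaternary centre Cb is fixed because only the ester cis to ring D on Cc can be reached, which forces the cis B/C fusion. The step needs oxygen to add first and at D6, secured by the two-atom tether (attack at D1 would demand a bridged ring), and it needs an aryl anion that meets no proton, secured by the non-enolisable gem-diester on Cb and aprotic conditions. With silicon on D6 and triflate on D1 the alkoxide cannot reach the sulfonyl group, and methoxide set free can at worst remove the second ester and give 29, the next intermediate.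

Step 20
Reactants: 28 pentacyclic keto ester
Product: 29 pentacyclic ketone (Cd = C=O; H on Cb; cis B/C fusion)
Conditions: LiCl (3 equiv), DMSO/H2O, 120 °C
Reagents that add atoms: none
Why: Krapcho dealkoxycarbonylation, in which chloride demethylates the ester of the non-enolisable β-keto ester, carbon dioxide is lost and the enolate is protonated to the only accessible cis ring fusion.

Step 21
Reactants: 29 pentacyclic ketone
Product: 30 Cd carbinol (OH on the concave face)
Conditions: NaBH4, THF/MeOH, 0 °C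
Reagents that add atoms: none
Why: Borohydride should reduce the aryl ketone from the convex face, and the carbinol configuration is immaterial because the centre is ionised next.

Step 22
Reactants: 30 Cd carbinol
Product: 31 octamethyl ether of the target
Conditions: anisole (10 equiv), Bi(OTf)3 (5 mol%), CH2Cl2, −20 °C
Reagents that add atoms: anisole, COc1ccccc1
Why: Acid ionises the carbinol to a cation stabilised by the ortho and para oxygens of ring D, and anisole attacks through its para carbon from the open convex face (intermolecular Friedel–Crafts alkylation), which puts the new aryl exo and the Cd hydrogen on the concave face as in the target.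

Step 23
Reactants: 31 octamethyl ether of the target
Product: 32 CNP0154244.2
Conditions: BBr3 (12 equiv), CH2Cl2, −78 → 25 °C; MeOH/H2O
Reagents that add atoms: none
Why: Lewis-acid demethylation with boron tribromide cleaves all eight aryl methyl ethers, and the trans dihydrofuran and the all-exo diquinane are the thermodynamically preferred arrangements, so no stereocentre should be lost.

**Compound list**

1 | 4-bromo-2,5-dimethoxybenzaldehyde | O=Cc1cc(OC)c(Br)cc1OC | starting material
2 | 4-bromo-2-hydroxy-5-methoxybenzaldehyde | O=Cc1cc(OC)c(Br)cc1O | intermediate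
3 | 2-(benzyloxy)-4-bromo-5-methoxybenzaldehyde | O=Cc1cc(OC)c(Br)cc1OCc1ccccc1 | intermediate
4 | methyl (E)-3-[2-(benzyloxy)-4-bromo-5-methoxyphenyl]prop-2-enoate | COC(=O)/C=C/c1cc(OC)c(Br)cc1OCc1ccccc1 | intermediate
5 | (E)-3-[2-(benzyloxy)-4-bromo-5-methoxyphenyl]prop-2-en-1-ol | OC/C=C/c1cc(OC)c(Br)cc1OCc1ccccc1 | intermediate
6 | (E)-3-[2-(benzyloxy)-4-bromo-5-methoxyphenyl]prop-2-en-1-yl methyl carbonate | COC(=O)OC/C=C/c1cc(OC)c(Br)cc1OCc1ccccc1 | intermediate
7 | methyl 2-(3,5-dimethoxyphenyl)acetate | COC(=O)Cc1cc(OC)cc(OC)c1 | starting material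
8 | dimethyl 2-(3,5-dimethoxyphenyl)propanedioate | COC(=O)C(C(=O)OC)c1cc(OC)cc(OC)c1 | intermediate
9 | sodium salt (enolate) of 8 | [Na+].COC(=O)[C-](C(=O)OC)c1cc(OC)cc(OC)c1 | intermediate
10 | dimethyl 2-{(1R)-1-[2-(benzyloxy)-4-bromo-5-methoxyphenyl]prop-2-en-1-yl}-2-(3,5-dimethoxyphenyl)propanedioate | COC(=O)C(C(=O)OC)(c1cc(OC)cc(OC)c1)[C@H](C=C)c1cc(OC)c(Br)cc1OCc1ccccc1 | intermediate
11 | dimethyl 2-{(1R)-1-[2-(benzyloxy)-4-bromo-5-methoxyphenyl]-2-oxoethyl}-2-(3,5-dimethoxyphenyl)propanedioate | COC(=O)C(C(=O)OC)(c1cc(OC)cc(OC)c1)[C@H](C=O)c1cc(OC)c(Br)cc1OCc1ccccc1 | intermediate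
12 | dimethyl 2-{(1R)-1-[2-(benzyloxy)-4-bromo-5-methoxyphenyl]-2-hydroxy-2-(4-methoxyphenyl)ethyl}-2-(3,5-dimethoxyphenyl)propanedioate, both carbinol epimers | COC(=O)C(C(=O)OC)(c1cc(OC)cc(OC)c1)[C@H](C(O)c1ccc(OC)cc1)c1cc(OC)c(Br)cc1OCc1ccccc1 | intermediate
13 | dimethyl (2R,3R)-2-[2-(benzyloxy)-4-bromo-5-methoxyphenyl]-4,6-dimethoxy-3-(4-methoxyphenyl)-2,3-dihydro-1H-indene-1,1-dicarboxylate (Ca R, Cc R, aryls trans) | COc1ccc([C@@H]2c3c(OC)cc(OC)cc3C(C(=O)OC)(C(=O)OC)[C@H]2c2cc(OC)c(Br)cc2OCc2ccccc2)cc1 | intermediate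
14 | 3,5-dimethoxybenzyl bromide | COc1cc(CBr)cc(OC)c1 | starting material
15 | 4-methoxybenzoyl chloride | COc1ccc(C(Cl)=O)cc1 | starting material
16 | (3,5-dimethoxybenzyl)zinc bromide | COc1cc(C[Zn]Br)cc(OC)c1 | intermediate
17 | 2-(3,5-dimethoxyphenyl)-1-(4-methoxyphenyl)ethan-1-one | COc1ccc(C(=O)Cc2cc(OC)cc(OC)c2)cc1 | intermediate
18 | dimethyl (2R,3R)-2-{2-(benzyloxy)-4-[1-(3,5-dimethoxyphenyl)-2-(4-methoxyphenyl)-2-oxoethyl]-5-methoxyphenyl}-4,6-dimethoxy-3-(4-methoxyphenyl)-2,3-dihydro-1H-indene-1,1-dicarboxylate, both C3 epimers | COc1ccc([C@@H]2c3c(OC)cc(OC)cc3C(C(=O)OC)(C(=O)OC)[C@H]2c2cc(OC)c(C(c3cc(OC)cc(OC)c3)C(=O)c3ccc(OC)cc3)cc2OCc2ccccc2)cc1 | intermediate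
19 | dimethyl (2R,3R)-2-{4-[1-(3,5-dimethoxyphenyl)-2-(4-methoxyphenyl)-2-oxoethyl]-2-hydroxy-5-methoxyphenyl}-4,6-dimethoxy-3-(4-methoxyphenyl)-2,3-dihydro-1H-indene-1,1-dicarboxylate, both C3 epimers | COc1ccc([C@@H]2c3c(OC)cc(OC)cc3C(C(=O)OC)(C(=O)OC)[C@H]2c2cc(OC)c(C(c3cc(OC)cc(OC)c3)C(=O)c3ccc(OC)cc3)cc2O)cc1 | intermediate
20 | dimethyl (2R,3R)-2-{4-[(1S,2S)-1-(3,5-dimethoxyphenyl)-2-hydroxy-2-(4-methoxyphenyl)ethyl]-2-hydroxy-5-methoxyphenyl}-4,6-dimethoxy-3-(4-methoxyphenyl)-2,3-dihydro-1H-indene-1,1-dicarboxylate | COc1ccc([C@@H]2c3c(OC)cc(OC)cc3C(C(=O)OC)(C(=O)OC)[C@H]2c2cc(OC)c([C@H](c3cc(OC)cc(OC)c3)[C@H](O)c3ccc(OC)cc3)cc2O)cc1 | intermediate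
21 | dimethyl (2R,3R)-2-{3-bromo-4-[(1S,2S)-1-(3,5-dimethoxyphenyl)-2-hydroxy-2-(4-methoxyphenyl)ethyl]-2-hydroxy-5-methoxyphenyl}-4,6-dimethoxy-3-(4-methoxyphenyl)-2,3-dihydro-1H-indene-1,1-dicarboxylate | COc1ccc([C@@H]2c3c(OC)cc(OC)cc3C(C(=O)OC)(C(=O)OC)[C@H]2c2cc(OC)c([C@H](c3cc(OC)cc(OC)c3)[C@H](O)c3ccc(OC)cc3)c(Br)c2O)cc1 | intermediate
22 | bis(trimethylsilyl) ether of 21 (OSiMe3 on D1 and on C2) | COc1ccc([C@@H]2c3c(OC)cc(OC)cc3C(C(=O)OC)(C(=O)OC)[C@H]2c2cc(OC)c([C@H](c3cc(OC)cc(OC)c3)[C@H](O[Si](C)(C)C)c3ccc(OC)cc3)c(Br)c2O[Si](C)(C)C)cc1 | intermediate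
23 | dimethyl (2R,3R)-2-{4-[(1S,2S)-1-(3,5-dimethoxyphenyl)-2-hydroxy-2-(4-methoxyphenyl)ethyl]-2-hydroxy-5-methoxy-3-(trimethylsilyl)phenyl}-4,6-dimethoxy-3-(4-methoxyphenyl)-2,3-dihydro-1H-indene-1,1-dicarboxylate | COc1ccc([C@@H]2c3c(OC)cc(OC)cc3C(C(=O)OC)(C(=O)OC)[C@H]2c2cc(OC)c([C@H](c3cc(OC)cc(OC)c3)[C@H](O)c3ccc(OC)cc3)c([Si](C)(C)C)c2O)cc1 | intermediate
24 | dimethyl (2R,3R)-2-{4-[(1S,2S)-1-(3,5-dimethoxyphenyl)-2-hydroxy-2-(4-methoxyphenyl)ethyl]-5-methoxy-2-[(trifluoromethanesulfonyl)oxy]-3-(trimethylsilyl)phenyl}-4,6-dimethoxy-3-(4-methoxyphenyl)-2,3-dihydro-1H-indene-1,1-dicarboxylate | COc1ccc([C@@H]2c3c(OC)cc(OC)cc3C(C(=O)OC)(C(=O)OC)[C@H]2c2cc(OC)c([C@H](c3cc(OC)cc(OC)c3)[C@H](O)c3ccc(OC)cc3)c([Si](C)(C)C)c2OS(=O)(=O)C(F)(F)F)cc1 | intermediate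
25 | dimethyl (2R,3R)-2-{4-[(1S,2S)-1-(3,5-dimethoxyphenyl)-2-(4-methoxyphenyl)-2-(trimethylsilyloxy)ethyl]-5-methoxy-2-[(trifluoromethanesulfonyl)oxy]-3-(trimethylsilyl)phenyl}-4,6-dimethoxy-3-(4-methoxyphenyl)-2,3-dihydro-1H-indene-1,1-dicarboxylate (aryne precursor) | COc1ccc([C@@H]2c3c(OC)cc(OC)cc3C(C(=O)OC)(C(=O)OC)[C@H]2c2cc(OC)c([C@H](c3cc(OC)cc(OC)c3)[C@H](O[Si](C)(C)C)c3ccc(OC)cc3)c([Si](C)(C)C)c2OS(=O)(=O)C(F)(F)F)cc1 | intermediate
26 | aryne alkoxide: 25 without both silyl groups and triflate, ring D as the D1–D6 aryne, potassium alkoxide on C2 | COc1ccc([C@@H]2c3c(OC)cc(OC)cc3C(C(=O)OC)(C(=O)OC)[C@H]2C2=CC(OC)=C([C@H](c3cc(OC)cc(OC)c3)[C@H]([O-])c3ccc(OC)cc3)C#C2)cc1.[K+] | intermediate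
27 | aryl potassium: ring E closed (O1–D6), carbanion on D1, gem-diester intact | COc1ccc([C@@H]2c3c(OC)cc(OC)cc3C(C(=O)OC)(C(=O)OC)[C@H]2c2cc(OC)c3c(O[C@H](c4ccc(OC)cc4)[C@H]3c3cc(OC)cc(OC)c3)[c-]2)cc1.[K+] | intermediate
28 | pentacyclic keto ester: skeleton of 31 with Cd = C=O and CO2Me on Cb (Ca R, Cb R, Cc R, C2 S, C3 S) | COc1ccc([C@@H]2c3c(OC)cc(OC)cc3[C@@]3(C(=O)OC)C(=O)c4c(cc(OC)c5c4O[C@H](c4ccc(OC)cc4)[C@H]5c4cc(OC)cc(OC)c4)[C@@H]23)cc1 | intermediate
29 | pentacyclic ketone: 28 with H on Cb, cis B/C fusion (Ca R, Cb S, Cc S, C2 S, C3 S; descriptors change by priority only) | COc1ccc([C@@H]2c3c(OC)cc(OC)cc3[C@H]3C(=O)c4c(cc(OC)c5c4O[C@H](c4ccc(OC)cc4)[C@H]5c4cc(OC)cc(OC)c4)[C@@H]23)cc1 | intermediate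
30 | Cd carbinol: 29 reduced, OH on the concave face (Cd R) | COc1ccc([C@@H]2c3c(OC)cc(OC)cc3[C@H]3[C@@H](O)c4c(cc(OC)c5c4O[C@H](c4ccc(OC)cc4)[C@H]5c4cc(OC)cc(OC)c4)[C@@H]23)cc1 | intermediate
31 | octamethyl ether of the target (Ca R, Cb R, Cc R, Cd R, C2 S, C3 S) | COc1ccc([C@@H]2c3c(OC)cc(OC)cc3[C@H]3[C@H](c4ccc(OC)cc4)c4c(cc(OC)c5c4O[C@H](c4ccc(OC)cc4)[C@H]5c4cc(OC)cc(OC)c4)[C@@H]23)cc1 | intermediate
32 | CNP0154244.2 (Ca R, Cb R, Cc R, Cd R, C2 S, C3 S) | Oc1ccc([C@@H]2c3c(O)cc(O)cc3[C@H]3[C@H](c4ccc(O)cc4)c4c(cc(O)c5c4O[C@H](c4ccc(O)cc4)[C@H]5c4cc(O)cc(O)c4)[C@@H]23)cc1 | target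

**Totals**

Total step count: 23 (21 in the main line, plus step 6 for the arylmalonate and step 11 for the side-chain ketone).
Longest linear sequence: 21 steps from 1 to 32 (steps 1–5, 7–10, 12–23).

**Steps most likely to fail**

1. Step 19. The relay may break through protonation of the D1 aryl anion before it acylates, through capture of the aryne by fluoride, or through fragmentation of the alkoxide before the aryne forms. Fallback with known chemistry, setting out from 21: copper-catalysed intramolecular C–O coupling of the side-chain alcohol with the D6 bromide (CuI, 3,4,7,8-tetramethyl-1,10-phenanthroline, Cs2CO3, toluene, 110 °C) should close ring E and give the dihydrobenzofuranol F1. Triflation (PhNTf2, Et3N) should give the aryl triflate F2. Palladium-catalysed triflate-to-bromide exchange (Pd2(dba)3, t-BuBrettPhos, KBr, KF, toluene, 100 °C) should give the aryl bromide F3. Bromine–lithium exchange with t-BuLi at −100 °C and Parham-type cyclisation of the D1 aryllithium onto the cis ester should then close ring C and rejoin the route at 28.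

2. Step 7. The tertiary, aryl-stabilised malonate anion may react slowly at the hindered allyl terminus, which would erode branched selectivity and enantioselectivity. Fallback, setting out from 6: the two bonds at Cb are made in the opposite order. Iridium-catalysed allylic alkylation with sodium dimethyl malonate (same catalyst) should give the allylmalonate F4, which has the same spatial arrangement but the descriptor S. Its sodium enolate is then arylated with (3,5-dimethoxyphenyl)(2,4,6-trimethoxyphenyl)iodonium tosylate in DMF (metal-free α-arylation of malonates, the trimethoxyphenyl group being the non-transferred ligand), which rejoins the route at 10.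

3. Step 14. Racemisation at C3 may be slower than reduction, so that the resolution is not dynamic and diastereomers form. Fallback, setting out from 19: catalyst control is replaced by substrate control and separation. NaBH4 in MeOH at −40 °C should reduce both C3 epimers in the Felkin–Anh sense and give 20 together with the (1R,2R) side-chain diastereomer F5. The two differ in their relation to the fixed indane centres and should separate by chromatography. F5 is oxidised back to 19 with MnO2 and recycled, and the route is rejoined at 20.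

**Further compounds**

F1 | step 19 | dihydrobenzofuranol: 21 with the O1–D6 bond in place of Br, free OH on D1, gem-diester intact | COc1ccc([C@@H]2c3c(OC)cc(OC)cc3C(C(=O)OC)(C(=O)OC)[C@H]2c2cc(OC)c3c(O[C@H](c4ccc(OC)cc4)[C@H]3c3cc(OC)cc(OC)c3)c2O)cc1
F2 | step 19 | aryl triflate of F1 (OTf on D1) | COc1ccc([C@@H]2c3c(OC)cc(OC)cc3C(C(=O)OC)(C(=O)OC)[C@H]2c2cc(OC)c3c(O[C@H](c4ccc(OC)cc4)[C@H]3c3cc(OC)cc(OC)c3)c2OS(=O)(=O)C(F)(F)F)cc1
F3 | step 19 | aryl bromide (Br on D1 in place of OTf) | COc1ccc([C@@H]2c3c(OC)cc(OC)cc3C(C(=O)OC)(C(=O)OC)[C@H]2c2cc(OC)c3c(O[C@H](c4ccc(OC)cc4)[C@H]3c3cc(OC)cc(OC)c3)c2Br)cc1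
F4 | step 7 | dimethyl 2-{(1S)-1-[2-(benzyloxy)-4-bromo-5-methoxyphenyl]prop-2-en-1-yl}propanedioate | COC(=O)C(C(=O)OC)[C@H](C=C)c1cc(OC)c(Br)cc1OCc1ccccc1
F5 | step 14 | (1R,2R) side-chain diastereomer of 20 | COc1ccc([C@@H]2c3c(OC)cc(OC)cc3C(C(=O)OC)(C(=O)OC)[C@H]2c2cc(OC)c([C@@H](c3cc(OC)cc(OC)c3)[C@@H](O)c3ccc(OC)cc3)cc2O)cc1
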